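## The problem

The target joins a quinolizidin-2-one (rings A and B, fused through N4–C27) to a 1-oxaquinolizidine (rings C and D, fused through N31–C17). Two polymethylene chains, C9–C14 from C8 to C15 and C19–C23 from C18 to C24, tie them into an 18-membered ring. Eight stereocentres must be set: C33 and C15 on ring C, C17 and C18 at the N,O-acetal, C2, C24 and C27 on ring A, and C8 on ring B. In the east, C17 and its α-carbon C18 can equilibrate through ring opening and enamine formation, and the target holds the all-equatorial trans-fused arrangement, so C15 and C33 can dictate them under thermodynamic control. In the west only C2 can come from the chiral pool; it has to pass its information to C27 and C8 through C24, the position next to the future iminium carbon. C24 is the awkward centre: its chain is cis to C8 on ring A (H24 syn to H27). In a trans-fused bicycle this would place the chain axial. The ketone flanked by C2–H and C24–H, the retro-Mannich-prone N4–C27–C24–C25=O array and the acid- and hydride-labile N,O-acetal forbid rough treatment late in the route. An N-acyliminium approach is possible because ring B shares N4–C27 with ring A and carries its chain on C8 trans to C24, which is the outcome of a chair-like attack on a ring-A iminium ion at C27 by a C8 nucleophile tethered to N4 through C5–C7.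

## Retrosynthesis

**C24–H and C9–C10 saturation, last.** Target 44 is taken back to the macrocyclic dienone 43, with an exocyclic (E)-C23=C24 enone and a C9=C10 olefin; only C–H bonds are cut. Hydrogen delivery is preferred to epimerizing the saturated ketone and to enolate protonation (no regiocontrol between C2–H and C24–H). In 43, allylic strain between C22 and C8 should hold C8 axial on ring A, so hydrogen must arrive anti to C8, giving H24 syn to H27. The precursor has one stereocentre fewer and no later step can disturb C24.

**C9=C10 by ring-closing metathesis.** 43 is opened to the acyclic enone diene 42. The C8 vinyl group is what an allylsilane cyclization leaves behind, so this cut costs no extra steps; closing at C23=C24 instead would need an enolate at high dilution. The forward reaction must tolerate two amines (as salts) and leave the trisubstituted enone alone.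

**C23=C24 by aldol condensation.** 42 is divided into quinolizidinone 24 and oxaquinolizidine aldehyde 39, two fragments of similar size. Ketone 24 has a single α-methylene group (C24), so kinetic enolization and dehydration can only give the exocyclic enone. Alkylating C24 instead would fix the chain trans to C8.

**Western fragment back to the cyclization product.** 24 comes from lactam ketal 21 by reduction of the C5 lactam (22), unmasking of the ketone and the C24 hydroxymethyl group (23), and retro-aldol loss of formaldehyde. The CH2OSi(i-Pr)3 group on C24 is a temporary control element: without it C2 alone would bias the iminium ion only weakly. The forward steps must not touch C2, C8 or C27.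

**C8–C27, the key cut.** 21 is opened to the N-acyl hemiaminal ether 20, which carries the (E)-allylsilane on the N4 acyl chain. One ring and two stereocentres (C8, C27) are removed. The forward step must attack C27 anti to the C24 substituent, pass through a chair, and cyclize faster than the cation loses its C24 proton.

**Ring-A precursor.** 20 arises from amide alcohol 18 by oxidation and hemiaminal formation (N4–C27), and 18 from amine 17 and acid 7 (N4–C5).
- 17 comes from lactam 15 by reductive opening (16) and loss of the carbamate. The lactam is the template in which C24 is set cis to the C2 methyl by kinetic protonation. Opening it avoids partial reduction of an N-acyl lactam, where the unhindered side-chain carbonyl would compete with the hindered ring carbonyl.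
- 15 goes back through ketal 13 and dione 12 to the Cbz amino acid 9 and Meldrum's acid 10, and 9 to (R)-3-amino-2-methylpropanoic acid 8.
- Acid 7 comes from acetate 4 by Ireland–Claisen rearrangement, which fixes the (E)-geometry, and 4 from 3, made from 1 and 2.

**Eastern fragment.** 39 comes from 37 via alcohol 38, and 37 from amino alcohol 31 and chloro aldehyde 35. Three bonds (O16–C17, N31–C17, N31–C30) and both rings form in one condensation that is self-correcting at C17 and C18.
- 31 goes back through 30, 29 and 27 to the (S)-amino acid 25 and Grignard reagent 28, so both halves draw their methyl stereocentre from the two enantiomers of one amino acid.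
- 35 comes from ester 34, made from 32 and 33.

## Roads not taken

**Alternative 1:** The cut is the C23=C24 bond of the macrocyclic exocyclic E-enone A1. In the forward key step a ring-A β-ketophosphonate anion at C24 condenses with a C23 aldehyde at the end of the C18 arm and closes the 18-membered ring.
- Merits: the olefination is regiodefined at C24, runs under mild base, needs no metal catalyst near two amines, and leads to the same enone-hydrogenation end-game used here.
- Weak points: the phosphonate must be placed at C24 of a β-amino ketone that has a second enolizable position at C2. The closure happens at a carbon flanked by the ring fusion. The plan says nothing about where C8 and C27 come from.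
- Comparison: as a ring closure it is probably as reliable as metathesis, or more so; the fallback for step 28 borrows it. The chosen plan sets against this a defined origin for C8 and C27 and an intermolecular, concentration-independent formation of the C23=C24 bond.

**Alternative 2:** The cut removes O16–C17, N31–C17 and N31–C30 of the oxaquinolizidine A2. In the forward key step a ketone at C17 and an azido alcohol form a spiro oxazinane, C30 migrates to N31 with loss of N2, and hydride adds to C17 of the iminium ether.
- Merits: three bonds and two rings in one operation, and a short eastern sequence.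
- Weak points: the less substituted carbon C30 has to migrate in preference to C18. The hydride must add to the correct face of C17. An alkyl azide must be carried. The quinolizidinone half, where the difficult stereochemistry lies, is untouched.
- Comparison: if the migration were selective it would beat steps 21–23 in step count. The chosen plan sets against this a condensation that corrects C17 and C18 thermodynamically, and a key step spent on the western half.

**Alternative 3:** The cut is the C24–C27 bond, held temporarily by an N–O–C23 bridge in the isoxazolidine cycloadduct A3. In the forward key step a ring-B nitrone adds across an (E)-enone.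
- Merits: the union is convergent, and C27 is set relative to C8 and C24 relative to C27 stereospecifically from the enone geometry. It could deliver the H24/H27 syn relationship directly; on this point it is better than the chosen plan, which creates that relationship only in the last step.
- Weak points: the C23 oxygen must be removed after N–O cleavage, through a β-hydroxy ketone prone to elimination. Ring A still has to be closed at N4–C3. Once the ketone and the amine are free, C24 is as labile as in any route and must be carried through those steps. The nitrone needs its own enantioselective synthesis for C8.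
- Comparison: the chosen plan sets against the early C24 control a C24 centre that is formed last and never exposed, and a chiral-pool origin for C8 and C27.

Key step: step 12

Remark on the chemistry: atom labels C1–C34 follow the target SMILES. Chloro aldehyde 35 is used as the racemate because C18 is set under equilibrium control in step 23, and 20 is a pair of C27 epimers that give one iminium ion.

## Route

Step 1
Reactants: 1 (trimethylsilyl)methylmagnesium chloride; 2 acrolein
Product: 3 1-(trimethylsilyl)but-3-en-2-ol (racemic)
Conditions: Et2O, −78 → 0 °C; aq. NH4Cl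
Reagents that add atoms: none
Why: 1,2-Addition of the Grignard reagent to the aldehyde gives the allylic β-hydroxysilane; the neutral work-up avoids Peterson elimination.

Step 2
Reactants: 3 1-(trimethylsilyl)but-3-en-2-ol
Product: 4 1-(trimethylsilyl)but-3-en-2-yl acetate (racemic)
Conditions: Ac2O, pyridine, DMAP (cat.), CH2Cl2, 0 °C → rt
Reagents that add atoms: acetic anhydride, CC(=O)OC(C)=O
Why: DMAP-catalysed acetylation under basic conditions, which the β-hydroxysilane tolerates; the acetate carbons become C5 and C6.

Step 3
Reactants: 4 1-(trimethylsilyl)but-3-en-2-yl acetate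
Product: 7 (E)-6-(trimethylsilyl)hex-4-enoic acid, via silyl ketene acetal 5 (not isolated), via silyl ester 6 (not isolated)
Conditions: LiN(i-Pr)2, THF, −78 °C; t-BuMe2SiCl, DMPU, −78 → 60 °C; then AcOH, THF/H2O, rt
Reagents that add atoms: none
Why: Ireland–Claisen rearrangement: O-silylation of the acetate enolate and [3,3] shift through a chair with the CH2SiMe3 group equatorial should give the (E)-alkene; mild hydrolysis of the silyl ester frees the acid without protodesilylation.

Step 4
Reactants: 8 (R)-3-amino-2-methylpropanoic acid
Product: 9 (R)-3-(benzyloxycarbonylamino)-2-methylpropanoic acid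
Conditions: CbzCl, NaOH, THF/H2O, 0 °C → rt
Reagents that add atoms: benzyl chloroformate, O=C(Cl)OCc1ccccc1
Why: Schotten–Baumann carbamoylation of the amine; the stereocentre (future C2) is not involved.

Step 5
Reactants: 9 (R)-3-(benzyloxycarbonylamino)-2-methylpropanoic acid; 10 Meldrum's acid
Product: 12 benzyl (5R)-5-methyl-2,4-dioxopiperidine-1-carboxylate, via acyl Meldrum's acid 11 (not isolated)
Conditions: EDC·HCl, DMAP, CH2Cl2, 0 °C → rt; then EtOAc, reflux
Reagents that add atoms: none
Why: Carbodiimide acylation of Meldrum's acid, then thermal loss of acetone to an acyl ketene that the carbamate nitrogen traps, then loss of CO2 (known route from N-protected β-amino acids to piperidine-2,4-diones); the acid carbon becomes C25 and the Meldrum's acid carbons C24 and C27.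

Step 6
Reactants: 12 benzyl (5R)-5-methyl-2,4-dioxopiperidine-1-carboxylate
Product: 13 benzyl (6R)-6-methyl-9-oxo-1,4-dioxa-8-azaspiro[4.5]decane-8-carboxylate
Conditions: Me3SiOCH2CH2OSiMe3, Me3SiOTf (cat.), CH2Cl2, −78 → −20 °C
Reagents that add atoms: 1,2-bis(trimethylsilyloxy)ethane, C[Si](C)(C)OCCO[Si](C)(C)C
Why: Silyl triflate-catalysed ketalization with the bis-silyl glycol ether at low temperature protects the C25 ketone without touching the N-acyl lactam or the carbamate.

Step 7
Reactants: 13 benzyl (6R)-6-methyl-9-oxo-1,4-dioxa-8-azaspiro[4.5]decane-8-carboxylate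
Product: 15 benzyl (6R,10R)-6-methyl-9-oxo-10-[(triisopropylsilyloxy)methyl]-1,4-dioxa-8-azaspiro[4.5]decane-8-carboxylate (C24 substituent cis to the C2 methyl), via trans-alkylated lactam 14 (not isolated)
Conditions: LiN(SiMe3)2, THF, −78 °C; i-Pr3SiOCH2Cl; then LiN(SiMe3)2, −78 °C; AcOH, −78 °C
Reagents that add atoms: (chloromethoxy)tri(propan-2-yl)silane, ClCO[Si](C(C)C)(C(C)C)C(C)C
Why: Enolate C-alkylation with a chloromethyl ether should occur anti to the pseudo-axial ketal oxygen and give mainly the trans isomer 14; re-enolization and kinetic axial protonation from the same open face turn the new group equatorial, cis to the C2 methyl.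

Step 8
Reactants: 15 cis-configured ketal lactam
Product: 16 benzyl N-[(2R)-2-{2-[(2R)-1-hydroxy-3-(triisopropylsilyloxy)propan-2-yl]-1,3-dioxolan-2-yl}propyl]carbamate
Conditions: LiBH4, THF/EtOH, 0 °C → rt
Reagents that add atoms: none
Why: Hydride attacks the ring carbonyl of the N-carbamoyl lactam, the hemiaminal opens to the aldehyde and is reduced further (reductive ring opening of N-acyl lactams); C24 and C2 are untouched and C27 is now a CH2OH group.

Step 9
Reactants: 16 ring-opened carbamate alcohol
Product: 17 (2R)-2-{2-[(2R)-1-aminopropan-2-yl]-1,3-dioxolan-2-yl}-3-(triisopropylsilyloxy)propan-1-ol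
Conditions: H2 (1 atm), Pd/C, MeOH, rt
Reagents that add atoms: none
Why: Hydrogenolysis of the benzyl carbamate under neutral conditions that leave the ketal and silyl ether intact.

Step 10
Reactants: 17 amino alcohol; 7 (E)-6-(trimethylsilyl)hex-4-enoic acid
Product: 18 (4E)-N-[(2R)-2-{2-[(2R)-1-hydroxy-3-(triisopropylsilyloxy)propan-2-yl]-1,3-dioxolan-2-yl}propyl]-6-(trimethylsilyl)hex-4-enamide
Conditions: EDC·HCl, HOBt, CH2Cl2, 0 °C → rt
Reagents that add atoms: none
Why: Carbodiimide/HOBt amide coupling; the amine reacts far faster than the primary alcohol and the allylsilane is inert.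

Step 11
Reactants: 18 amide alcohol
Product: 20 ring-A N-acyl hemiaminal methyl ether (N4 acylated by (E)-6-(trimethylsilyl)hex-4-enoyl; C27 OMe as both epimers; C24 CH2OSi(i-Pr)3 cis to the C2 methyl; C25 dioxolane), via amido aldehyde 19 (not isolated)
Conditions: Dess–Martin periodinane, pyridine, CH2Cl2, 0 °C; then MeOH, PPTS (cat.), 3 Å MS, CH2Cl2, rt
Reagents that add atoms: methanol, CO
Why: Buffered Dess–Martin oxidation gives δ-amido aldehyde 19, which closes to the six-membered N-acyl hemiaminal and is fixed as its methyl ether under mild acid (amido-aldehyde route to cyclic N-acyliminium precursors); C24 is kept by avoiding base.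

Step 12
Reactants: 20 ring-A N-acyl hemiaminal methyl ether
Product: 21 vinyl quinolizidinone lactam ketal (C8 vinyl trans to C24 on ring B; C24 CH2OSi(i-Pr)3 trans to C8 and cis to the C2 methyl on ring A)
Conditions: BF3·OEt2, CH2Cl2, −78 → −20 °C
Reagents that add atoms: none
Why: BF3 ionizes either C27 epimer of 20 to the same ring-A N-acyliminium ion, and C8 (the γ-carbon of the allylsilane) attacks C27 with loss of Me3Si, leaving the vinyl group C9=C10. The closest known reaction type is the intramolecular addition of allylsilanes to cyclic N-acyliminium ions (aza-Sakurai cyclization) giving vinyl-substituted quinolizidinones. Ring B closes as a six-membered ring with the N4=C27 bond inside the new ring (endo) and the C8=C9 alkene outside it (exo). C8 is controlled by a chair-like transition state in which the rest of the (E)-allylsilane sits pseudo-equatorially, giving H8 anti to H27. C27 is controlled by ring A: the planar N-acyl tether can only deliver C8 into an equatorial position on ring A, and with the C24 group and the C2 methyl both pseudo-equatorial this means attack anti to the C24 substituent, the other face requiring both groups to turn syn-diaxial. The step needs this facial selectivity, and it needs the cation to cyclize faster than it loses the C24 proton to an enamide; the cis-configured C24 group secures the first, and low temperature with a reactive, well-placed allylsilane the second. The C25 ketal removes any ketone-based enolization and is expected to survive BF3·OEt2 at low temperature.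

Step 13
Reactants: 21 vinyl quinolizidinone lactam ketal
Product: 22 vinyl quinolizidine ketal (tertiary amine; substituents as in 21)
Conditions: LiAlH4, THF, 0 °C → reflux
Reagents that add atoms: none
Why: LiAlH4 reduces the tertiary lactam to the tertiary amine; ketal, silyl ether and vinyl group are inert.

Step 14
Reactants: 22 vinyl quinolizidine ketal
Product: 23 1-(hydroxymethyl)-3-methyl-9-vinylquinolizidin-2-one (C24 CH2OH trans to C8)
Conditions: 2 M HCl, THF, 45 °C; then NaHCO3
Reagents that add atoms: water, O
Why: Aqueous acid hydrolyses the dioxolane and the silyl ether in one operation; the β-hydroxy ketone stays as the all-equatorial C24 epimer.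

Step 15
Reactants: 23 β-hydroxy ketone
Product: 24 (3R,9R,9aR)-9-ethenyl-3-methyloctahydro-2H-quinolizin-2-one
Conditions: K2CO3 (cat.), MeOH, 50 °C
Reagents that add atoms: none
Why: Base-catalysed retro-aldol loss of formaldehyde from the α-hydroxymethyl ketone removes the C24 control group; the C2 methyl stays equatorial, its preferred position in this trans-fused ketone.

Step 16
Reactants: 25 (S)-3-amino-2-methylpropanoic acid
Product: 26 (S)-3-(tert-butoxycarbonylamino)-2-methylpropanoic acid
Conditions: Boc2O, NaOH, dioxane/H2O, 0 °C → rt
Reagents that add atoms: di-tert-butyl dicarbonate, CC(C)(C)OC(=O)OC(=O)OC(C)(C)C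
Why: Standard carbamate protection of the amine; the stereocentre (future C33) is not involved.

Step 17
Reactants: 26 (S)-3-(tert-butoxycarbonylamino)-2-methylpropanoic acid
Product: 27 tert-butyl N-[(2S)-3-[methoxy(methyl)amino]-2-methyl-3-oxopropyl]carbamate
Conditions: MeNHOMe·HCl, EDC·HCl, HOBt, N-methylmorpholine, CH2Cl2, 0 °C → rt
Reagents that add atoms: N,O-dimethylhydroxylamine hydrochloride, CNOC.Cl
Why: Carbodiimide coupling to the Weinreb amide; a β-amino acid cannot racemize through an oxazolone.

Step 18
Reactants: 27 Weinreb amide; 28 hex-5-enylmagnesium bromide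
Product: 29 tert-butyl N-[(2S)-2-methyl-3-oxonon-8-en-1-yl]carbamate
Conditions: THF, 0 °C (2.5 equiv of 28); aq. NH4Cl
Reagents that add atoms: none
Why: Grignard addition to the Weinreb amide stops at the ketone through the magnesium chelate; the first equivalent only deprotonates the carbamate.

Step 19
Reactants: 29 amino ketone
Product: 30 tert-butyl N-[(2S,3R)-3-hydroxy-2-methylnon-8-en-1-yl]carbamate
Conditions: (S)-2-methyl-CBS-oxazaborolidine (cat.), catecholborane, toluene, −78 °C
Reagents that add atoms: none
Why: Corey–Bakshi–Shibata reduction: the catalyst distinguishes the branched from the unbranched ketone substituent and should give the (R)-carbinol C15; Felkin–Anh control by C33 points the same way (2,3-anti), and catecholborane at −78 °C spares the terminal alkene.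

Step 20
Reactants: 30 carbamate alcohol
Product: 31 (2S,3R)-1-amino-2-methylnon-8-en-3-ol
Conditions: HCl, dioxane, 0 °C → rt; then aq. NaOH
Reagents that add atoms: none
Why: Acidolysis of the Boc group; the unactivated terminal alkene does not add HCl under these conditions.

Step 21
Reactants: 32 methyl 5-chloropentanoate; 33 (5-bromopentyloxy)(tert-butyl)dimethylsilane
Product: 34 methyl 7-(tert-butyldimethylsilyloxy)-2-(3-chloropropyl)heptanoate (racemic)
Conditions: LiN(i-Pr)2, THF, −78 °C; DMPU, 33, −78 → −20 °C
Reagents that add atoms: none
Why: Ester enolate alkylation with a primary bromide in the presence of DMPU; at low temperature the enolate does not displace its own δ-chloride.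

Step 22
Reactants: 34 chloro ester
Product: 35 7-(tert-butyldimethylsilyloxy)-2-(3-chloropropyl)heptanal (racemic)
Conditions: i-Bu2AlH, CH2Cl2, −78 °C
Reagents that add atoms: none
Why: Low-temperature i-Bu2AlH reduction of the ester stops at the aldehyde through the stable aluminium hemiacetal.

Step 23
Reactants: 31 (2S,3R)-1-amino-2-methylnon-8-en-3-ol; 35 chloro aldehyde
Product: 37 all-equatorial trans-fused 1-oxaquinolizidine (C15 hex-5-enyl; C33 methyl; C18 5-(tert-butyldimethylsilyloxy)pentyl), via tetrahydro-1,3-oxazine 36 (not isolated)
Conditions: MgSO4, CH2Cl2, rt; then K2CO3, NaI (cat.), MeCN, 60 °C; then AcOH (cat.), MeOH, 50 °C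
Reagents that add atoms: none
Why: Condensation of the 1,3-amino alcohol with the aldehyde gives oxazine 36, whose nitrogen displaces the chloride of the 3-chloropropyl arm to close ring D (known amino alcohol/5-haloaldehyde route to 1-oxaquinolizidines); C17 and, through the ring-opened iminium/enamine, C18 should equilibrate to the all-equatorial trans-fused bicycle dictated by C15 and C33.

Step 24
Reactants: 37 oxaquinolizidine silyl ether
Product: 38 oxaquinolizidine alcohol (C18 5-hydroxypentyl)
Conditions: Bu4NF, THF, rt
Reagents that add atoms: none
Why: Fluoride cleavage of the primary silyl ether; the tertiary N,O-acetal is inert to fluoride.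

Step 25
Reactants: 38 oxaquinolizidine alcohol
Product: 39 oxaquinolizidine aldehyde (C18 chain ending in the C23 aldehyde)
Conditions: (COCl)2, DMSO, CH2Cl2, −78 °C; Et3N, −78 → 0 °C
Reagents that add atoms: none
Why: Swern oxidation works on tertiary amino alcohols and, being basic and cold, keeps the N,O-acetal closed.

Step 26
Reactants: 24 quinolizidinone; 39 oxaquinolizidine aldehyde
Product: 40 aldol adduct (β-hydroxy ketone; C23 and C24 as epimer mixtures)
Conditions: LiN(i-Pr)2, THF, −78 °C; then 39, −78 °C
Reagents that add atoms: none
Why: The amide base removes a proton from the only α-methylene group (C24) and not from the C2 methine; the lithium enolate adds to aldehyde 39 (directed aldol), and the new centres at C23 and C24 are erased in step 27.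

Step 27
Reactants: 40 aldol adduct
Product: 42 acyclic (E)-enone diene (C23=C24; C8 vinyl; C15 hex-5-enyl), via mesylate 41 (not isolated)
Conditions: MsCl, Et3N, CH2Cl2, 0 °C; then DBU, rt
Reagents that add atoms: none
Why: Mesylation and E1cB elimination give the conjugated exocyclic enone, expected as the (E)-isomer with C22 turned away from the carbonyl oxygen.

Step 28
Reactants: 42 acyclic (E)-enone diene
Product: 43 macrocyclic dienone (9,10;23,24-tetradehydro target; C9=C10 as E/Z mixture)
Conditions: camphorsulfonic acid (2.2 equiv), second-generation Hoveyda–Grubbs catalyst, CH2Cl2 (high dilution), 40 °C; then aq. NaHCO3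
Reagents that add atoms: none
Why: Ring-closing metathesis of the two terminal alkenes forms the 18-membered ring; protonating both amines protects the catalyst and locks the N,O-acetal, the trisubstituted electron-poor enone does not take part, and the C9=C10 geometry is irrelevant.

Step 29
Reactants: 43 macrocyclic dienone
Product: 44 target CNP0236330.1
Conditions: H2 (1 atm), Pd/C, EtOAc, rt
Reagents that add atoms: none
Why: Heterogeneous hydrogenation saturates C9=C10 and adds hydrogen across C23=C24; allylic 1,3-strain between C22 and C8 should hold C8 axial on ring A (cis-fused invertomer) and block that face, so hydrogen arrives anti to C8 and sets H24 syn to H27 as in the target; no later step can epimerize C24 or C2.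

## Compound list

1 | (trimethylsilyl)methylmagnesium chloride | C[Si](C)(C)C[Mg]Cl | starting material
2 | acrolein | C=CC=O | starting material
3 | 1-(trimethylsilyl)but-3-en-2-ol (racemic) | C=CC(O)C[Si](C)(C)C | intermediate
4 | 1-(trimethylsilyl)but-3-en-2-yl acetate (racemic) | C=CC(OC(C)=O)C[Si](C)(C)C | intermediate
5 | tert-butyldimethylsilyl ketene acetal of 4 | C=C(O[Si](C)(C)C(C)(C)C)OC(C=C)C[Si](C)(C)C | intermediate
6 | tert-butyldimethylsilyl (E)-6-(trimethylsilyl)hex-4-enoate | C[Si](C)(C)C/C=C/CCC(=O)O[Si](C)(C)C(C)(C)C | intermediate
7 | (E)-6-(trimethylsilyl)hex-4-enoic acid | C[Si](C)(C)C/C=C/CCC(=O)O | intermediate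
8 | (R)-3-amino-2-methylpropanoic acid | NC[C@@H](C)C(=O)O | starting material
9 | (R)-3-(benzyloxycarbonylamino)-2-methylpropanoic acid | O=C(NC[C@@H](C)C(=O)O)OCc1ccccc1 | intermediate
10 | Meldrum's acid (2,2-dimethyl-1,3-dioxane-4,6-dione) | CC1(C)OC(=O)CC(=O)O1 | starting material
11 | acyl Meldrum's acid from 9 | CC1(C)OC(=O)C(C(=O)[C@H](C)CNC(=O)OCc2ccccc2)C(=O)O1 | intermediate
12 | benzyl (5R)-5-methyl-2,4-dioxopiperidine-1-carboxylate | C[C@@H]1CN(C(=O)OCc2ccccc2)C(=O)CC1=O | intermediate
13 | benzyl (6R)-6-methyl-9-oxo-1,4-dioxa-8-azaspiro[4.5]decane-8-carboxylate | C[C@@H]1CN(C(=O)OCc2ccccc2)C(=O)CC13OCCO3 | intermediate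
14 | trans-alkylated lactam (C24 epimer of 15, CH2OSi(i-Pr)3 trans to the C2 methyl) | C[C@@H]1CN(C(=O)OCc2ccccc2)C(=O)[C@@H](CO[Si](C(C)C)(C(C)C)C(C)C)C13OCCO3 | intermediate
15 | benzyl (6R,10R)-6-methyl-9-oxo-10-[(triisopropylsilyloxy)methyl]-1,4-dioxa-8-azaspiro[4.5]decane-8-carboxylate (C24 group cis to C2 methyl) | C[C@@H]1CN(C(=O)OCc2ccccc2)C(=O)[C@H](CO[Si](C(C)C)(C(C)C)C(C)C)C13OCCO3 | intermediate
16 | benzyl N-[(2R)-2-{2-[(2R)-1-hydroxy-3-(triisopropylsilyloxy)propan-2-yl]-1,3-dioxolan-2-yl}propyl]carbamate | OC[C@H](CO[Si](C(C)C)(C(C)C)C(C)C)C1(OCCO1)[C@H](C)CNC(=O)OCc1ccccc1 | intermediate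
17 | (2R)-2-{2-[(2R)-1-aminopropan-2-yl]-1,3-dioxolan-2-yl}-3-(triisopropylsilyloxy)propan-1-ol | OC[C@H](CO[Si](C(C)C)(C(C)C)C(C)C)C1(OCCO1)[C@H](C)CN | intermediate
18 | (4E)-N-[(2R)-2-{2-[(2R)-1-hydroxy-3-(triisopropylsilyloxy)propan-2-yl]-1,3-dioxolan-2-yl}propyl]-6-(trimethylsilyl)hex-4-enamide | OC[C@H](CO[Si](C(C)C)(C(C)C)C(C)C)C1(OCCO1)[C@H](C)CNC(=O)CC/C=C/C[Si](C)(C)C | intermediate
19 | amido aldehyde (C27 aldehyde of 18) | O=C[C@H](CO[Si](C(C)C)(C(C)C)C(C)C)C1(OCCO1)[C@H](C)CNC(=O)CC/C=C/C[Si](C)(C)C | intermediate
20 | ring-A N-acyl hemiaminal methyl ether (C27 epimers; C24 CH2OSi(i-Pr)3 cis to C2 methyl; C25 dioxolane) | C[C@@H]1CN(C(=O)CC/C=C/C[Si](C)(C)C)C(OC)[C@H](CO[Si](C(C)C)(C(C)C)C(C)C)C12OCCO2 | intermediate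
21 | vinyl quinolizidinone lactam ketal (H8 anti to H27; C24 group trans to C8, cis to C2 methyl) | C[C@@H]1CN2C(=O)CC[C@H](C=C)[C@H]2[C@H](CO[Si](C(C)C)(C(C)C)C(C)C)C13OCCO3 | intermediate
22 | vinyl quinolizidine ketal (amine from 21) | C[C@@H]1CN2CCC[C@H](C=C)[C@H]2[C@H](CO[Si](C(C)C)(C(C)C)C(C)C)C13OCCO3 | intermediate
23 | 1-(hydroxymethyl)-3-methyl-9-vinylquinolizidin-2-one (CH2OH trans to C8) | C[C@@H]1CN2CCC[C@H](C=C)[C@H]2[C@H](CO)C1=O | intermediate
24 | (3R,9R,9aR)-9-ethenyl-3-methyloctahydro-2H-quinolizin-2-one | C[C@@H]1CN2CCC[C@H](C=C)[C@H]2CC1=O | intermediate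
25 | (S)-3-amino-2-methylpropanoic acid | NC[C@H](C)C(=O)O | starting material
26 | (S)-3-(tert-butoxycarbonylamino)-2-methylpropanoic acid | CC(C)(C)OC(=O)NC[C@H](C)C(=O)O | intermediate
27 | tert-butyl N-[(2S)-3-[methoxy(methyl)amino]-2-methyl-3-oxopropyl]carbamate | CC(C)(C)OC(=O)NC[C@H](C)C(=O)N(C)OC | intermediate
28 | hex-5-enylmagnesium bromide | C=CCCCC[Mg]Br | starting material
29 | tert-butyl N-[(2S)-2-methyl-3-oxonon-8-en-1-yl]carbamate | CC(C)(C)OC(=O)NC[C@H](C)C(=O)CCCCC=C | intermediate
30 | tert-butyl N-[(2S,3R)-3-hydroxy-2-methylnon-8-en-1-yl]carbamate | CC(C)(C)OC(=O)NC[C@H](C)[C@H](O)CCCCC=C | intermediate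
31 | (2S,3R)-1-amino-2-methylnon-8-en-3-ol | NC[C@H](C)[C@H](O)CCCCC=C | intermediate
32 | methyl 5-chloropentanoate | COC(=O)CCCCCl | starting material
33 | (5-bromopentyloxy)(tert-butyl)dimethylsilane | CC(C)(C)[Si](C)(C)OCCCCCBr | starting material
34 | methyl 7-(tert-butyldimethylsilyloxy)-2-(3-chloropropyl)heptanoate (racemic) | COC(=O)C(CCCCl)CCCCCO[Si](C)(C)C(C)(C)C | intermediate
35 | 7-(tert-butyldimethylsilyloxy)-2-(3-chloropropyl)heptanal (racemic) | O=CC(CCCCl)CCCCCO[Si](C)(C)C(C)(C)C | intermediate
36 | tetrahydro-1,3-oxazine from 31 and 35 (C17/C18 epimer mixture) | C=CCCCC[C@H]1OC(NC[C@@H]1C)C(CCCCl)CCCCCO[Si](C)(C)C(C)(C)C | intermediate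
37 | all-equatorial trans-fused 1-oxaquinolizidine silyl ether (C15 hex-5-enyl, C33 methyl, C18 silyloxypentyl) | C=CCCCC[C@H]1O[C@H]2[C@H](CCCCCO[Si](C)(C)C(C)(C)C)CCCN2C[C@@H]1C | intermediate
38 | oxaquinolizidine alcohol | C=CCCCC[C@H]1O[C@H]2[C@H](CCCCCO)CCCN2C[C@@H]1C | intermediate
39 | oxaquinolizidine aldehyde (C23 aldehyde) | C=CCCCC[C@H]1O[C@H]2[C@H](CCCCC=O)CCCN2C[C@@H]1C | intermediate
40 | aldol adduct (C23, C24 epimer mixture) | C[C@@H]1CN2CCC[C@H](C=C)[C@H]2C(C(O)CCCC[C@@H]3CCCN4C[C@H](C)[C@@H](CCCCC=C)O[C@@H]34)C1=O | intermediate
41 | mesylate of 40 | C[C@@H]1CN2CCC[C@H](C=C)[C@H]2C(C(OS(C)(=O)=O)CCCC[C@@H]3CCCN4C[C@H](C)[C@@H](CCCCC=C)O[C@@H]34)C1=O | intermediate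
42 | acyclic (E)-enone diene | C[C@@H]1CN2CCC[C@H](C=C)[C@H]2/C(=C\CCCC[C@@H]3CCCN4C[C@H](C)[C@@H](CCCCC=C)O[C@@H]34)C1=O | intermediate
43 | macrocyclic dienone (9,10;23,24-tetradehydro target) | C[C@@H]1CN2CCC[C@@H]3C=CCCCC[C@H]4O[C@H]5[C@H](CCCC/C=C(/C1=O)[C@H]32)CCCN5C[C@@H]4C | intermediate
44 | target CNP0236330.1 | C[C@@H]1CN2CCC[C@@H]3CCCCCC[C@H]4O[C@H]5[C@H](CCCCC[C@@H](C1=O)[C@H]32)CCCN5C[C@@H]4C | target

## Step count and least certain steps

Total: 29 steps. Longest linear sequence: 16 steps from 8 (steps 4–15 and 26–29).

**Step 12 (key step).** The most likely failure is proton loss from C24 of the N-acyliminium ion. This would scramble the C24 control centre, erode the facial selectivity at C27, or stop the reaction at the enamide. The fallback closes ring B through the less acidic N-alkyl iminium ion. Setting out from 18, LiAlH4 should reduce the amide to the secondary amine alcohol F1. Oxidation of the primary alcohol of its trifluoroacetate salt with Dess–Martin periodinane should give the amino aldehyde in its ring-closed form, the cyclic carbinolamine F2. Camphorsulfonic acid in MeCN should then ionize F2, and the allylsilane should close ring B in a Mannich-type cyclization that gives amine 22 directly, where the route is rejoined.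

**Step 15.** The most likely failure is that dehydration of 23 to the α-methylene ketone, followed by its oligomerization, outruns the retro-aldol cleavage. The fallback removes the C24 carbon by decarboxylation. Setting out from 22, Bu4NF should give the ketal alcohol F3, Swern oxidation the ketal aldehyde F4, and NaClO2 oxidation the ketal acid F5. Warm aqueous HCl should then hydrolyse the ketal and expel CO2 in one operation, returning to 24.

**Step 28.** The most likely failure is slow initiation at the hindered C8 vinyl group together with catalyst loss to the amines, so that intermolecular metathesis and oligomers dominate at the dilution needed. The fallback makes C9=C10 intermolecularly and closes the ring at C23=C24. Setting out from 24, kinetic enolization and ClP(O)(OEt)2 should give the enol phosphate F6, which LiN(i-Pr)2 should rearrange by 1,3-phosphorus shift to the β-ketophosphonate F7. Cross-metathesis of F7 with an excess of 39 (both as camphorsulfonates) should give the phosphonate aldehyde F8. An intramolecular Horner–Wadsworth–Emmons reaction (LiCl, DBU, MeCN, high dilution) should then close the macrocycle to 43, where the route is rejoined.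

**Step 29.** The most likely failure is migration of the C23=C24 double bond into ring A on the palladium surface, or hydrogen delivery to the wrong face of C24. The fallback separates the two reductions and sets C24 by protonation. Setting out from 43, RhCl(PPh3)3 and H2 should saturate only the disubstituted C9=C10 bond and give the 23,24-didehydro macrocycle F9. Conjugate reduction with [(Ph3P)CuH]6 and kinetic protonation of the resulting C24 enolate by a hindered phenol should then give 44.

## Further compounds

F1 | step 12 | secondary amine alcohol (amide of 18 reduced to CH2) | OC[C@H](CO[Si](C(C)C)(C(C)C)C(C)C)C1(OCCO1)[C@H](C)CNCCC/C=C/C[Si](C)(C)C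
F2 | step 12 | cyclic carbinolamine (ring-A N-alkyl hemiaminal, C27 epimers) | C[C@@H]1CN(CCC/C=C/C[Si](C)(C)C)C(O)[C@H](CO[Si](C(C)C)(C(C)C)C(C)C)C12OCCO2
F3 | step 15 | ketal alcohol (22 without the silyl group) | C[C@@H]1CN2CCC[C@H](C=C)[C@H]2[C@H](CO)C13OCCO3
F4 | step 15 | ketal aldehyde | C[C@@H]1CN2CCC[C@H](C=C)[C@H]2[C@H](C=O)C13OCCO3
F5 | step 15 | ketal acid | C[C@@H]1CN2CCC[C@H](C=C)[C@H]2[C@H](C(=O)O)C13OCCO3
F6 | step 28 | diethyl enol phosphate of 24 (C24=C25) | C[C@@H]1CN2CCC[C@H](C=C)[C@H]2C=C1OP(=O)(OCC)OCC
F7 | step 28 | C24 β-ketophosphonate of 24 | C[C@@H]1CN2CCC[C@H](C=C)[C@H]2C(P(=O)(OCC)OCC)C1=O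
F8 | step 28 | phosphonate aldehyde (F7 and 39 joined at C9=C10) | C[C@@H]1CN2CCC[C@H](C=CCCCC[C@H]3O[C@H]4[C@H](CCCCC=O)CCCN4C[C@@H]3C)[C@H]2C(P(=O)(OCC)OCC)C1=O
F9 | step 29 | 23,24-didehydro macrocycle (C9–C10 saturated) | C[C@@H]1CN2CCC[C@@H]3CCCCCC[C@H]4O[C@H]5[C@H](CCCC/C=C(/C1=O)[C@H]32)CCCN5C[C@@H]4C
A1 | alternative 1 | macrocyclic exocyclic E-enone (23,24-didehydro target) | C[C@@H]1CN2CCC[C@@H]3CCCCCC[C@H]4O[C@H]5[C@H](CCCC/C=C(/C1=O)[C@H]32)CCCN5C[C@@H]4C
A2 | alternative 2 | trans-fused oxaquinolizidine with C9 and C23 handles | C=CCCCC[C@@H]1CCCN2C[C@H](C)[C@@H](CCCCCCOCc3ccccc3)O[C@@H]12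
A3 | alternative 3 | isoxazolidine cycloadduct | CCC(=O)[C@@H]1[C@@H](CCCCOCc2ccccc2)ON2CCC[C@H](CCCCCCCO[Si](C)(C)C(C)(C)C)[C@@H]12
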